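Start from the partner. The forming of target and its over-reaction both run in proportion to partner, so as a first reckoning I matched two flasks with the same substrate charge at the same exposure: partner in equivalents, multiplied by time. That match was rough: the undoing of target into substrate and partner runs without partner.

| setting | Wednesday's | flask |
|---|---|---|
| substrate | 15 mM | 15 mM |
| coupling partner | 5 equiv | 2.50 equiv |
| remark | run made earlier |  |
| time |  | 40 h |

Wednesday's run (percent of the substrate charged)

| time / h | target / % |
|---|---|
| 0.667 | 64.6 |
| 1.00 | 60.2 |
| 1.33 | 52.5 |
| 2.50 | 31.8 |
| 3.00 | 26.2 |
| 5.00 | 11.9 |
| 8.00 | 3.9 |

(standard deviation of a reading: 0.3 percentage points)

- the best time, 40 h at the latest, for target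
- the amount of target, in percent of the substrate charged, at that time

- the analysis behind the earlier runs scatters by 0.3 percentage points, standard deviation
- reactions considered so far: substrate + coupling partner <-> target; substrate + coupling partner <-> isomer of the product; coupling partner + target -> over-reaction product

Wednesday's highest reading was its first, 64.6% at 0.667 h, so I put its top near there. Scaling by the charges alone, the flask would reach that state at 1.33 h. But partner gets spent, and on this reckoning both flasks have spent the same equivalents at equal exposure, a larger share of the flask's charge.

So I needed that spending. Wednesday's tail fell at 0.382 /h, and integrating that loss over the target present gave about 16.4% of the charge gone to over-reaction product by the first reading. The tail's lower partner understates this, while the target's earlier lower level overstates it, so I let the two errors stand against each other. One equivalent per target and two per over-reaction product gave 0.975 equiv, the partner bill of the top. Isomer would add to it, and an earlier top would take from it.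

Charge minus bill stretched the time to 1.76 h. That is too long, since the bill falls due gradually and the average partner stands above its final value. The first reading might also lie past the top, but the next two intervals lost 4.4 percentage points and then 7.7 points, so the curve was still rounding there. I settled near the low end, with a height close to Wednesday's.

The forecast said 1.4 h and 64%: “Both steps are first order in partner, so the peak height shouldn't depend on equivalents”. The flask gave 1.35 h and 61.5%.

    substrate + coupling partner ⇌ target (K = 300 /M, k = 0.838 /M/min)
    substrate + coupling partner ⇌ isomer of the product (K = 4700 /M, k = 0.0431 /M/min)
    coupling partner + target → over-reaction product (k = 0.143 /M/min)

Over-reaction is the largest single effect on that height: without it the flask tops at 82.4%, against 61.5%. At its top the flask had spent 0.954 equiv of partner, close to the bill. The neighbour charged with 0.620 equiv started below that bill, and its best was 36.2%. There partner was the limiting reagent: at 40.0 h it held 9.69% of its own charge, with 58.5% of the substrate unreacted.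

(All runs are simulated with made-up constants; noise was put on by code.)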